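**Plan**

1. Cuts, in retrosynthetic order: the amide N–C(O) bond (side chain = (E)-7-oxododec-2-enoic acid, from δ-decalactone); the two C–O bonds of the C7–C8 epoxide and the C9 carbonyl (back to a ring B alkene and a protected C9 carbinol); C3–N (back to a C3 carboxyl, Curtius); C3–C4 (intramolecular Reformatsky); C5–C4 (formaldehyde) and C9–O (oxa-Michael) of a p-quinol.
2. Forward: ring B is the dearomatised ring of methyl 3-(4-hydroxyphenyl)propanoate, whose propanoate arm supplies C2, C3 and the carboxyl; ring A is closed onto it by SmI2; nitrogen, the side chain, the C9 ketone and the epoxide follow.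
3. Enabling feature: numbered as bicyclo[3.3.1]nonan-9-one (C1 carbinol bridgehead, C2–C4 in ring A, C5 bridgehead, C6–C8 in ring B, C9 carbonyl), the cis C3–N/C4–OH pair on ring A is a disguised cis-β-hydroxy acid, and the quaternary C1 holds the C2–C3 arm cis to a C4 aldehyde on C5 of ring B, so C3–C4 can close ring A as an aldol.
4. Stereochemistry: C1 and C9–O from a chiral phosphoric acid desymmetrisation of the achiral p-quinol; C5 and C6 by substrate control (aldol anti to the dioxolane, axial hydride); C3 and C4 from the samarium chelate on the exo face; C3–N by retention in the Curtius step; the epoxide by hydroxyl-directed exo delivery.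
5. C9 is carried as a carbinol inside a C1/C9 acetal through the SmI2 step (a ketone next to the C1 oxygen would not survive SmI2) and is oxidised late.

Key step: step 9

Remarks on the chemistry:
- Numbering and faces: all ring compounds carry the target numbering above (ring B = C1, C9, C5, C6, C7, C8; C4 is the carbon added to C5). On ring B, β is the face bearing the C1 oxygen and α the face bearing the C2 arm. In the bicycle, exo is the face of a ring turned away from the other ring.
- Assumption: the (R)-configured phosphoric acid is taken to give the enantiomer drawn for 4; if the sense proves opposite, its (S)-enantiomer is used and nothing else changes.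
- δ-Decalactone is used as the racemate; its stereocentre ends as the side-chain ketone.

**Route**

Step 1
Reactants: 1 methyl 3-(4-hydroxyphenyl)propanoate
Product: 2 p-quinol methyl ester
Conditions: PhI(OAc)2, MeCN/H2O (3:1), 0 °C
Reagents that add atoms: water, O
Why: Oxidative dearomatisation of a p-alkylphenol by trivalent iodine, with water captured at the para carbon, is a standard route to p-quinols; the product is achiral and its two enone halves are enantiotopic.

Step 2
Reactants: 2 p-quinol methyl ester
Product: 4 cis-fused isobutylidene dioxolane enone, via hemiacetal 3 (not isolated)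
Conditions: iPrCHO (3 equiv), (R)-3,3′-bis(2,4,6-triisopropylphenyl)-1,1′-binaphthyl-2,2′-diyl hydrogen phosphate (5 mol %), CH2Cl2, rt
Reagents that add atoms: isobutyraldehyde, CC(C)C=O
Why: This is the chiral phosphoric acid-catalysed acetalisation/oxa-Michael desymmetrisation known for p-quinols: hemiacetal 3 adds 5-exo-trig to one of the two enantiotopic enones under catalyst control, which sets C1 and C9 at once (the two oxygens are necessarily cis) and leaves isopropyl on the convex face.

Step 3
Reactants: 4 cis-fused isobutylidene dioxolane enone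
Product: 6 C5-hydroxymethyl enone, via lithium dienolate 5 (not isolated)
Conditions: LiN(iPr)2 (1.05 equiv), THF, −78 °C; anhydrous HCHO (THF solution), −78 °C; AcOH
Reagents that add atoms: formaldehyde, C=O
Why: Kinetic α′-deprotonation (there is no γ-hydrogen, and the ester enolises more slowly) followed by aldol addition to formaldehyde introduces C4; the electrophile enters anti to the neighbouring C9 oxygen, as in alkylations of 3-substituted cyclohexanone enolates, so CH2OH on C5 is α, cis to the propanoate arm, which is also the more stable arrangement.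

Step 4
Reactants: 6 C5-hydroxymethyl enone
Product: 7 C4/C6 diol
Conditions: NaBH4, CeCl3·7H2O, MeOH, −78 °C
Reagents that add atoms: none
Why: Luche 1,2-reduction: in the conformer with C5–CH2OH and C9–O equatorial, axial hydride attack from the α face should give the equatorial β carbinol at C6, trans to C5–C4, and the ester is untouched.

Step 5
Reactants: 7 C4/C6 diol
Product: 8 bis-TIPS ether
Conditions: iPr3SiOTf (2.5 equiv), 2,6-lutidine, CH2Cl2, 0 °C → rt
Reagents that add atoms: triisopropylsilyl triflate, CC(C)[Si](OS(=O)(=O)C(F)(F)F)(C(C)C)C(C)C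
Why: Silyl triflate silylation of both hydroxyls; triisopropylsilyl is chosen because the C6 ether must later outlast the acid that removes the acetal.

Step 6
Reactants: 8 bis-TIPS ether
Product: 9 C6-TIPS ether primary alcohol
Conditions: HF·pyridine, pyridine, THF, 0 °C → rt
Reagents that add atoms: none
Why: Fluoride-mediated desilylation is much faster at the primary ether than at the hindered secondary allylic one, a routine differentiation, and the acetal and ester are inert to buffered HF.

Step 7
Reactants: 9 C6-TIPS ether primary alcohol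
Product: 12 α-bromo ester alcohol, via silyl ketene acetal 10 (not isolated), via bromo ester silyl ether 11 (not isolated)
Conditions: LiN(iPr)2 (2.3 equiv), Me3SiCl (3 equiv), THF, −78 °C; NBS, −78 → −40 °C; 1 M HCl, THF, 0 °C
Reagents that add atoms: N-bromosuccinimide, O=C1CCC(=O)N1Br
Why: α-Bromination of an ester through its ketene silyl acetal (enolisation with in situ Me3SiCl trapping, then NBS) is standard; the free hydroxyl is silylated in the same pot and freed again by the acidic work-up, and C3 forms as both epimers, which converge in step 9.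

Step 8
Reactants: 12 α-bromo ester alcohol
Product: 13 α-bromo ester aldehyde
Conditions: Dess–Martin periodinane, NaHCO3, CH2Cl2, 0 °C → rt
Reagents that add atoms: none
Why: Dess–Martin oxidation under buffered, non-basic conditions should give the aldehyde without epimerising C5 or eliminating the β-silyloxy group, and the α-bromo ester is inert.

Step 9
Reactants: 13 α-bromo ester aldehyde
Product: 15 bicyclic β-hydroxy ester, via samarium enolate 14 (not isolated)
Conditions: SmI2 (2.5 equiv), THF, −78 °C, slow addition of 13 (final 0.005 M); 0.1 M HCl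
Reagents that add atoms: none
Why: Two electrons from SmI2 cleave the C3–Br bond, so both bromide epimers give the same trivalent samarium ester enolate 14, which adds to the C4 aldehyde on C5; the closest known reaction type is the SmI2-mediated intramolecular Reformatsky (aldol) cyclisation of α-halo esters onto aldehydes. Ring A closes in a 6-(enolexo)-exo-trig mode through the conformer of ring B in which the C2–C3 arm and the formyl group, both α, are 1,3-diaxial, an arrangement made available by the quaternary C1 and the cis relationship set in steps 2 and 3. C4 is controlled by a closed samarium-bridged six-membered transition state in which the metal-bound aldehyde oxygen lies on the open exo face of the forming ring and the small formyl hydrogen points into the cleft toward C7, which should give the exo (axial) carbinol. C3 is controlled by the same chelate, which requires the ester gauche to the new oxygen and therefore exo, cis to the hydroxyl; the endo position is also blocked by C7. The step needs reduction of C–Br ahead of C=O and survival of the epimerisable C5 centre and of the β-silyloxy group: α-bromo esters are reduced far faster than aldehydes at −78 °C, SmI2 is not basic, and no ketone is present because C9 is an acetal-protected carbinol. High dilution and slow addition of 13 to the reductant keep intermolecular aldol addition down.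

Step 10
Reactants: 15 bicyclic β-hydroxy ester
Product: 16 O4-TIPS ester
Conditions: iPr3SiOTf, 2,6-lutidine, CH2Cl2, 0 °C → rt
Reagents that add atoms: triisopropylsilyl triflate, CC(C)[Si](OS(=O)(=O)C(F)(F)F)(C(C)C)C(C)C
Why: Silyl triflate silylation of the hindered axial carbinol blocks O4, so that the isocyanate of step 12 is not captured internally and C9–OH is later the only free secondary hydroxyl.

Step 11
Reactants: 16 O4-TIPS ester
Product: 17 C3 carboxylic acid
Conditions: Me3SnOH, ClCH2CH2Cl, 80 °C; 1 M HCl
Reagents that add atoms: trimethyltin hydroxide, C[Sn](C)(C)O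
Why: Me3SnOH cleaves hindered methyl esters under nearly neutral conditions, which avoids the β-elimination of the C4 silyloxy group and the epimerisation of C3 that hydroxide could cause.

Step 12
Reactants: 17 C3 carboxylic acid
Product: 20 C3 allyl carbamate, via acyl azide 18 (not isolated), via isocyanate 19 (not isolated)
Conditions: (PhO)2P(O)N3, Et3N, toluene, rt → 90 °C; allyl alcohol (excess), 90 °C
Reagents that add atoms: diphenylphosphoryl azide, [N-]=[N+]=NP(=O)(Oc1ccccc1)Oc1ccccc1; allyl alcohol, C=CCO
Why: Curtius rearrangement: acyl azide 18 loses N2 with migration of C3 to nitrogen with retention of configuration, and isocyanate 19 is trapped by allyl alcohol as the carbamate, so the exo carboxyl becomes the exo nitrogen.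

Step 13
Reactants: 20 C3 allyl carbamate
Product: 21 C3 amine
Conditions: Pd(PPh3)4 (5 mol %), morpholine, THF, rt
Reagents that add atoms: none
Why: Tsuji–Trost-type deallylation: zerovalent palladium transfers the allyl group to morpholine and CO2 is lost, freeing the amine under neutral conditions that leave silyl ethers, acetal and ring alkene untouched.

Step 14
Reactants: 22 δ-decalactone
Product: 23 lactol (6-pentyloxan-2-ol)
Conditions: iBu2AlH (1.1 equiv), CH2Cl2, −78 °C; H2O
Reagents that add atoms: none
Why: Partial reduction of a lactone by iBu2AlH at −78 °C stops at the lactol because the tetrahedral aluminate is stable at that temperature.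

Step 15
Reactants: 23 lactol (6-pentyloxan-2-ol)
Product: 25 tert-butyl (E)-7-hydroxydodec-2-enoate, via 5-hydroxydecanal 24 (not isolated)
Conditions: Ph3P=CHCO2tBu, toluene, 80 °C
Reagents that add atoms: tert-butyl (triphenylphosphoranylidene)acetate, CC(C)(C)OC(=O)C=P(c1ccccc1)(c1ccccc1)c1ccccc1
Why: Wittig olefination of the open hydroxy aldehyde form with a stabilised ylide gives the (E)-enoate, and the neutral conditions avoid oxa-Michael closure of the 7-hydroxy enoate.

Step 16
Reactants: 25 tert-butyl (E)-7-hydroxydodec-2-enoate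
Product: 26 tert-butyl (E)-7-oxododec-2-enoate
Conditions: Dess–Martin periodinane, CH2Cl2, rt
Reagents that add atoms: none
Why: Dess–Martin oxidation of the secondary alcohol to the ketone, which also removes the racemic stereocentre.

Step 17
Reactants: 26 tert-butyl (E)-7-oxododec-2-enoate
Product: 27 (E)-7-oxododec-2-enoic acid
Conditions: CF3CO2H, CH2Cl2, rt
Reagents that add atoms: none
Why: Acidolysis of the tert-butyl ester (loss of isobutene) frees the acid without base, which could trigger intramolecular Michael addition of the ketone enolate.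

Step 18
Reactants: 21 C3 amine; 27 (E)-7-oxododec-2-enoic acid
Product: 29 acetal-protected bis-TIPS amide, via benzotriazolyl ester 28 (not isolated)
Conditions: N-ethyl-N′-(3-dimethylaminopropyl)carbodiimide hydrochloride, 1-hydroxybenzotriazole, iPr2NEt, CH2Cl2, 0 °C → rt
Reagents that add atoms: none
Why: Carbodiimide amide coupling through the benzotriazolyl ester; the primary amine is the only nucleophile present and the alkene geometry is untouched.

Step 19
Reactants: 29 acetal-protected bis-TIPS amide
Product: 30 C1/C9 diol amide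
Conditions: CF3CO2H/H2O (4:1), CH2Cl2, 0 °C → rt
Reagents that add atoms: none
Why: Acid-catalysed hydrolysis of the aldehyde-derived dioxolane frees the C1/C9 diol; triisopropylsilyl ethers, the unsaturated amide and the ketone tolerate aqueous trifluoroacetic acid, and the bridgehead C1–O bond cannot ionise.

Step 20
Reactants: 30 C1/C9 diol amide
Product: 31 bis-TIPS C9 ketone
Conditions: Dess–Martin periodinane, NaHCO3, CH2Cl2, rt
Reagents that add atoms: none
Why: Dess–Martin oxidation of the only secondary hydroxyl gives the α-hydroxy ketone; the tertiary C1 hydroxyl cannot be oxidised, and a trigonal C9 relieves the 1,3-interaction with the C6 silyl ether.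

Step 21
Reactants: 31 bis-TIPS C9 ketone
Product: 32 alkene triol
Conditions: HF·pyridine, THF, 0 °C → rt
Reagents that add atoms: none
Why: Fluoride cleavage of both silyl ethers under acidic buffering; basic fluoride is avoided because the product is a double β-hydroxy ketone prone to retro-aldol cleavage, whereas dehydration is impossible since C5 is a bridgehead.

Step 22
Reactants: 32 alkene triol
Product: 33 target
Conditions: VO(acac)2 (5 mol %), tBuOOH, CH2Cl2, 0 °C → rt
Reagents that add atoms: tert-butyl hydroperoxide, CC(C)(C)OO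
Why: Hydroxyl-directed epoxidation: the pseudo-axial C6 allylic hydroxyl (and the C1 hydroxyl) should deliver oxygen to the exo face of C7=C8, which is also the only open face, so the epoxide forms cis to O6; the electron-poor alkene of the unsaturated amide has no allylic hydroxyl and should not react.

**Compound list**

1 | methyl 3-(4-hydroxyphenyl)propanoate | COC(=O)CCc1ccc(O)cc1 | starting material
2 | methyl 3-(1-hydroxy-4-oxocyclohexa-2,5-dien-1-yl)propanoate (p-quinol, achiral) | COC(=O)CCC1(O)C=CC(=O)C=C1 | intermediate
3 | isobutyraldehyde hemiacetal at the tertiary hydroxyl of 2 (either configuration at the hemiacetal carbon; not isolated) | COC(=O)CCC1(OC(O)C(C)C)C=CC(=O)C=C1 | intermediate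
4 | methyl 3-[(2S,3aR,7aS)-2-isopropyl-5-oxo-3a,4,5,7a-tetrahydro-1,3-benzodioxol-7a-yl]propanoate (C1–O and C9–O both β, isopropyl exo, C6 ketone, C7=C8) | COC(=O)CC[C@@]1(O[C@@H](C(C)C)O2)[C@H]2CC(=O)C=C1 | intermediate
5 | lithium C5=C6 dienolate of 4 (not isolated) | COC(=O)CC[C@@]1(O[C@@H](C(C)C)O2)[C@H]2C=C(O[Li])C=C1 | intermediate
6 | 4 bearing CH2OH (C4) on C5, α: trans to the C9 oxygen and cis to the propanoate arm | COC(=O)CC[C@@]1(O[C@@H](C(C)C)O2)[C@H]2[C@@H](CO)C(=O)C=C1 | intermediate
7 | diol from 6: C6 hydroxyl β (cis to the C1 and C9 oxygens, trans to C5–CH2OH) | COC(=O)CC[C@@]1(O[C@@H](C(C)C)O2)[C@H]2[C@@H](CO)[C@H](O)C=C1 | intermediate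
8 | O4,O6-bis(triisopropylsilyl) ether of 7 | COC(=O)CC[C@@]1(O[C@@H](C(C)C)O2)[C@H]2[C@@H](CO[Si](C(C)C)(C(C)C)C(C)C)[C@H](O[Si](C(C)C)(C(C)C)C(C)C)C=C1 | intermediate
9 | O6-triisopropylsilyl ether with free primary C4 hydroxyl | COC(=O)CC[C@@]1(O[C@@H](C(C)C)O2)[C@H]2[C@@H](CO)[C@H](O[Si](C(C)C)(C(C)C)C(C)C)C=C1 | intermediate
10 | methyl trimethylsilyl ketene acetal of 9 with O4 as trimethylsilyl ether (not isolated) | COC(O[Si](C)(C)C)=CC[C@@]1(O[C@@H](C(C)C)O2)[C@H]2[C@@H](CO[Si](C)(C)C)[C@H](O[Si](C(C)C)(C(C)C)C(C)C)C=C1 | intermediate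
11 | methyl 2-bromo ester (C3, both epimers) with O4 as trimethylsilyl ether (not isolated) | COC(=O)C(Br)C[C@@]1(O[C@@H](C(C)C)O2)[C@H]2[C@@H](CO[Si](C)(C)C)[C@H](O[Si](C(C)C)(C(C)C)C(C)C)C=C1 | intermediate
12 | methyl 2-bromo ester (C3, both epimers) with free C4 hydroxyl | COC(=O)C(Br)C[C@@]1(O[C@@H](C(C)C)O2)[C@H]2[C@@H](CO)[C@H](O[Si](C(C)C)(C(C)C)C(C)C)C=C1 | intermediate
13 | ring B α-bromo ester aldehyde (C3 both epimers; CHO on C5 α, cis to the bromo ester arm; C6–OTIPS β; C1/C9 isobutylidene acetal β; C7=C8) | COC(=O)C(Br)C[C@@]1(O[C@@H](C(C)C)O2)[C@H]2[C@@H](C=O)[C@H](O[Si](C(C)C)(C(C)C)C(C)C)C=C1 | intermediate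
14 | diiodosamarium ester enolate of 13 (trivalent samarium; not isolated) | COC(O[Sm](I)I)=CC[C@@]1(O[C@@H](C(C)C)O2)[C@H]2[C@@H](C=O)[C@H](O[Si](C(C)C)(C(C)C)C(C)C)C=C1 | intermediate
15 | bicyclic β-hydroxy ester: CO2Me on C3 exo, C4–OH exo (cis), C6–OTIPS exo, C1/C9 isobutylidene acetal, C7=C8 | COC(=O)[C@H]1C[C@@]2(O[C@@H](C(C)C)O3)[C@H]3[C@H]([C@H](O[Si](C(C)C)(C(C)C)C(C)C)C=C2)[C@H]1O | intermediate
16 | O4-triisopropylsilyl ether of 15 | COC(=O)[C@H]1C[C@@]2(O[C@@H](C(C)C)O3)[C@H]3[C@H]([C@H](O[Si](C(C)C)(C(C)C)C(C)C)C=C2)[C@H]1O[Si](C(C)C)(C(C)C)C(C)C | intermediate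
17 | C3 carboxylic acid from 16 (carboxyl exo) | OC(=O)[C@H]1C[C@@]2(O[C@@H](C(C)C)O3)[C@H]3[C@H]([C@H](O[Si](C(C)C)(C(C)C)C(C)C)C=C2)[C@H]1O[Si](C(C)C)(C(C)C)C(C)C | intermediate
18 | acyl azide of 17 (not isolated) | [N-]=[N+]=NC(=O)[C@H]1C[C@@]2(O[C@@H](C(C)C)O3)[C@H]3[C@H]([C@H](O[Si](C(C)C)(C(C)C)C(C)C)C=C2)[C@H]1O[Si](C(C)C)(C(C)C)C(C)C | intermediate
19 | C3 isocyanate, nitrogen exo (not isolated) | O=C=N[C@H]1C[C@@]2(O[C@@H](C(C)C)O3)[C@H]3[C@H]([C@H](O[Si](C(C)C)(C(C)C)C(C)C)C=C2)[C@H]1O[Si](C(C)C)(C(C)C)C(C)C | intermediate
20 | C3 allyl carbamate | C=CCOC(=O)N[C@H]1C[C@@]2(O[C@@H](C(C)C)O3)[C@H]3[C@H]([C@H](O[Si](C(C)C)(C(C)C)C(C)C)C=C2)[C@H]1O[Si](C(C)C)(C(C)C)C(C)C | intermediate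
21 | C3 primary amine (exo) | N[C@H]1C[C@@]2(O[C@@H](C(C)C)O3)[C@H]3[C@H]([C@H](O[Si](C(C)C)(C(C)C)C(C)C)C=C2)[C@H]1O[Si](C(C)C)(C(C)C)C(C)C | intermediate
22 | δ-decalactone (6-pentyloxan-2-one, racemic) | CCCCCC1CCCC(=O)O1 | starting material
23 | 6-pentyloxan-2-ol (lactol, mixture of isomers) | CCCCCC1CCCC(O)O1 | intermediate
24 | 5-hydroxydecanal (open form of 23; not isolated) | CCCCCC(O)CCCC=O | intermediate
25 | tert-butyl (E)-7-hydroxydodec-2-enoate (racemic) | CCCCCC(O)CCC/C=C/C(=O)OC(C)(C)C | intermediate
26 | tert-butyl (E)-7-oxododec-2-enoate | CCCCCC(=O)CCC/C=C/C(=O)OC(C)(C)C | intermediate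
27 | (E)-7-oxododec-2-enoic acid | CCCCCC(=O)CCC/C=C/C(=O)O | intermediate
28 | benzotriazol-1-yl (E)-7-oxododec-2-enoate (not isolated) | CCCCCC(=O)CCC/C=C/C(=O)On1nnc2ccccc12 | intermediate
29 | C3 (E)-7-oxododec-2-enamide with C1/C9 isobutylidene acetal and O4,O6-bis-TIPS | CCCCCC(=O)CCC/C=C/C(=O)N[C@H]1C[C@@]2(O[C@@H](C(C)C)O3)[C@H]3[C@H]([C@H](O[Si](C(C)C)(C(C)C)C(C)C)C=C2)[C@H]1O[Si](C(C)C)(C(C)C)C(C)C | intermediate
30 | C1,C9-diol amide (C9–OH cis to C1–OH; O4,O6-bis-TIPS) | CCCCCC(=O)CCC/C=C/C(=O)N[C@H]1C[C@@]2(O)[C@H](O)[C@H]([C@H](O[Si](C(C)C)(C(C)C)C(C)C)C=C2)[C@H]1O[Si](C(C)C)(C(C)C)C(C)C | intermediate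
31 | C9 ketone with C1–OH free and O4,O6-bis-TIPS | CCCCCC(=O)CCC/C=C/C(=O)N[C@H]1C[C@@]2(O)C(=O)[C@H]([C@H](O[Si](C(C)C)(C(C)C)C(C)C)C=C2)[C@H]1O[Si](C(C)C)(C(C)C)C(C)C | intermediate
32 | C1,C4,C6-triol C9 ketone with C7=C8 alkene (the target lacking the epoxide oxygen) | CCCCCC(=O)CCC/C=C/C(=O)N[C@H]1C[C@@]2(O)C(=O)[C@H]([C@H](O)C=C2)[C@H]1O | intermediate
33 | target | CCCCCC(=O)CCC/C=C/C(=O)N[C@H]1C[C@@]2(O)C(=O)[C@H]([C@H](O)[C@@H]3O[C@@H]32)[C@H]1O | target

**Totals and risks**

Total step count: 22. Longest linear sequence: 18 steps (steps 1–13 and 18–22); the side-chain acid takes 4 steps (14–17).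

Steps most likely to fail:

Step 9. The ring closure may stall because the diaxial conformer of ring B is poorly populated, leaving the enolate to be protonated or to react intermolecularly, or the aldehyde faces may not be well differentiated.

Step 3. The lithium dienolate may expel the C9 acetal oxygen by β-elimination, or the aldolate may add further formaldehyde or revert. The fallback never leaves a free enolate in the presence of the electrophile: from 4, LiN(iPr)2 with Me3SiCl present at −78 °C gives the trimethylsilyl dienol ether F1, which is isolated and submitted to a Mukaiyama aldol addition with aqueous formaldehyde under Sc(OTf)3 catalysis (THF/H2O, rt), returning to the route at 6.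

Step 2. Enantiofacial discrimination between the two enones may be insufficient. The fallback delivers the C9 oxygen as a boronic acid hemiester under bifunctional base catalysis instead of as a hemiacetal under acid. From 2, PhB(OH)2 and N-[3,5-bis(trifluoromethyl)phenyl]-N′-[(8α,9S)-6′-methoxycinchonan-9-yl]thiourea (toluene, rt) should give, by intramolecular oxa-Michael addition, the cis-fused phenylboronate F2 (the catalyst enantiomer series being chosen for the sense needed). Mild oxidative work-up (aqueous H2O2) frees the cis-diol hydroxy ketone F3, and acetalisation with isobutyraldehyde (pyridinium p-toluenesulfonate, MgSO4, CH2Cl2) rejoins the route at 4.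

Further compounds
F1 | step 3 | trimethylsilyl C5=C6 dienol ether of 4 | COC(=O)CC[C@@]1(O[C@@H](C(C)C)O2)[C@H]2C=C(O[Si](C)(C)C)C=C1
F2 | step 2 | cis-fused phenylboronate of the C1/C9 diol (C6 ketone, C7=C8) | COC(=O)CC[C@@]1(OB(c3ccccc3)O2)[C@H]2CC(=O)C=C1
F3 | step 2 | cis-C1,C9-diol hydroxy ketone | COC(=O)CC[C@@]1(O)[C@H](O)CC(=O)C=C1
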